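**Assumption:** an (R)-selective Old-Yellow-Enzyme-type ene-reductase for dienone 3 is found by screening a standard panel; all named reagents are commercial.

## Retrosynthetic overview

1. Target 21 ⇒ Mitsunobu esterification of allylic alcohol 19 with p-coumaric acid; C15 comes from vinyl iodide 18 plus formaldehyde; the acrylate comes from late α-methylenation of an acetate side chain.
2. The C3=C4 alkene and the trans ring fusion (C5–H) ⇒ reductive 1,3-transposition (allylic diazene) of the 3β-allylic alcohol 12, made from bicyclic enone 10.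
3. Ring B (formed second) ⇒ intramolecular vinylogous Michael addition of the γ-methyl group of cyclohexenone 9 onto a tethered enoate, which also sets C7.
4. Ring A (formed first, carries quaternary C10) ⇒ enzymatic desymmetrisation of the prochiral 4,4-disubstituted cyclohexadienone 3, obtained by oxidative dearomative para-allylation of p-cresol.

## Route

Step 1
Reactants: 1 p-cresol (4-methylphenol); 2 allyltrimethylsilane
Product: 3 4-methyl-4-(prop-2-en-1-yl)cyclohexa-2,5-dien-1-one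
Conditions: PhI(OAc)2 (1.1 equiv), allylTMS (4 equiv), (CF3)2CHOH, −10 °C to rt
Reagents that add atoms: none
Why: Hypervalent-iodine oxidative dearomatisation gives a phenoxenium ion that the allylsilane traps at the methyl-bearing para carbon (oxidative Hosomi–Sakurai allylation), forming the quaternary carbon in an achiral, Cs-symmetric dienone.

Step 2
Reactants: 3 4-methyl-4-(prop-2-en-1-yl)cyclohexa-2,5-dien-1-one
Product: 4 (4R)-4-methyl-4-(prop-2-en-1-yl)cyclohex-2-en-1-one
Conditions: ene-reductase (OYE family, (R)-selective hit), NADP+ (cat.), glucose, glucose dehydrogenase, KPi buffer pH 7.5, 5% DMSO, 30 °C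
Reagents that add atoms: none
Why: Enzymatic desymmetrising conjugate reduction (flavin hydride to Cβ, then protonation at Cα) of one enantiotopic enone arm turns the prochiral quaternary carbon into the (R)-stereocentre (C10 of the target); the hindered product enone is a poor substrate, so reduction stops.

Step 3
Reactants: 4 (4R)-4-methyl-4-(prop-2-en-1-yl)cyclohex-2-en-1-one
Product: 6 (4R)-3,4-dimethyl-4-(prop-2-en-1-yl)cyclohex-2-en-1-one, via silyl enol ether 5 (not isolated)
Conditions: MeMgBr, CuBr·SMe2 (10 mol%), TMSCl, THF, −78 °C; then IBX·4-methoxypyridine N-oxide, DMSO, rt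
Reagents that add atoms: methylmagnesium bromide C[Mg]Br
Why: Copper-catalysed conjugate methylation with silyl trapping, then IBX dehydrogenation of the regiodefined silyl enol ether, reinstalls the enone with the future C6 methyl on the β-carbon; the transient methine stereocentre is erased and the quaternary centre is untouched.

Step 4
Reactants: 6 (4R)-3,4-dimethyl-4-(prop-2-en-1-yl)cyclohex-2-en-1-one
Product: 7 3-[(1S)-1,2-dimethyl-4-oxocyclohex-2-en-1-yl]propanal
Conditions: PdCl2(PhCN)2 (10 mol%), CuCl2·2H2O (10 mol%), AgNO2 (5 mol%), O2 (1 atm), t-BuOH/MeNO2, rt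
Reagents that add atoms: dioxygen O=O
Why: Nitrite-modified, aldehyde-selective (anti-Markovnikov) Wacker oxidation of the terminal alkene; the enone is inert and no stereocentre is touched (the descriptor changes to S by CIP priority only).

Step 5
Reactants: 7 3-[(1S)-1,2-dimethyl-4-oxocyclohex-2-en-1-yl]propanal; 8 methyl (triphenylphosphoranylidene)acetate
Product: 9 methyl (2E)-5-[(1S)-1,2-dimethyl-4-oxocyclohex-2-en-1-yl]pent-2-enoate
Conditions: CH2Cl2, rt
Reagents that add atoms: none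
Why: Wittig olefination with a stabilised ylide reacts only at the aldehyde and gives the (E)-enoate that will accept the ring-B-forming Michael addition.

Step 6
Reactants: 9 methyl (2E)-5-[(1S)-1,2-dimethyl-4-oxocyclohex-2-en-1-yl]pent-2-enoate
Product: 10 methyl 2-[(2R,4aS)-4a-methyl-7-oxo-1,2,3,4,4a,5,6,7-octahydronaphthalen-2-yl]acetate
Conditions: t-BuOK (0.2 equiv), t-BuOH/THF, 0 °C to rt (equilibrating)
Reagents that add atoms: none
Why: Intramolecular vinylogous Michael addition (6-(enolendo)-exo-trig) of the thermodynamic exocyclic dienolate closes ring B and leaves C5 sp2; the chair transition state and reversibility place the CH2CO2Me group equatorial, cis to the axial angular methyl, which sets C7 as R.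

Step 7
Reactants: 10 methyl 2-[(2R,4aS)-4a-methyl-7-oxo-1,2,3,4,4a,5,6,7-octahydronaphthalen-2-yl]acetate
Product: 11 methyl 2-[(2R,4aS)-8-iodo-4a-methyl-7-oxo-1,2,3,4,4a,5,6,7-octahydronaphthalen-2-yl]acetate
Conditions: I2 (2.5 equiv), pyridine/CH2Cl2 1:1, rt, dark
Reagents that add atoms: iodine II
Why: Johnson α-iodination of the enone (amine conjugate addition, enolate iodination, elimination) places a handle for C15 on C4, as is done on Wieland–Miescher-type enones.

Step 8
Reactants: 11 methyl 2-[(2R,4aS)-8-iodo-4a-methyl-7-oxo-1,2,3,4,4a,5,6,7-octahydronaphthalen-2-yl]acetate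
Product: 12 methyl 2-[(2R,4aS,7S)-7-hydroxy-8-iodo-4a-methyl-1,2,3,4,4a,5,6,7-octahydronaphthalen-2-yl]acetate
Conditions: NaBH4, CeCl3·7H2O, MeOH, −78 to −40 °C
Reagents that add atoms: none
Why: Luche 1,2-reduction delivers hydride axially on the face opposite the angular methyl, giving the pseudo-equatorial 3β-alcohol (7S, cis to the methyl) without touching the ester or the vinyl iodide.

Step 9
Reactants: 12 methyl 2-[(2R,4aS,7S)-7-hydroxy-8-iodo-4a-methyl-1,2,3,4,4a,5,6,7-octahydronaphthalen-2-yl]acetate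
Product: 15 methyl 2-[(2R,4aS,8aR)-8-iodo-4a-methyl-1,2,3,4,4a,5,6,8a-octahydronaphthalen-2-yl]acetate, via sulfonylhydrazine 13 (not isolated), via allylic diazene 14 (not isolated)
Conditions: 2-nitrobenzenesulfonylhydrazide (NBSH), PPh3, DEAD, N-methylmorpholine, −30 °C, then rt
Reagents that add atoms: none
Why: Myers reductive 1,3-transposition: Mitsunobu displacement inverts C3 to the α-hydrazine, sulfinate loss gives the α-diazene, and its suprafacial retro-ene loss of N2 delivers H to C5 on the α-face, setting the trans ring fusion (8aR) and moving the alkene to C3=C4.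

Step 10
Reactants: 15 methyl 2-[(2R,4aS,8aR)-8-iodo-4a-methyl-1,2,3,4,4a,5,6,8a-octahydronaphthalen-2-yl]acetate
Product: 18 methyl 2-[(2R,4aS,8aR)-8-iodo-4a-methyl-1,2,3,4,4a,5,6,8a-octahydronaphthalen-2-yl]prop-2-enoate, via Mannich base 16 (not isolated), via ammonium iodide 17 (not isolated)
Conditions: LDA, THF, −78 °C; CH2=NMe2+ I−; then MeI, MeOH, rt; then DBU, CH2Cl2
Reagents that add atoms: Eschenmoser's salt (N,N-dimethylmethyleneiminium iodide) C=[N+](C)C.[I-]
Why: Ester enolate Mannich reaction, N-quaternisation and E1cB elimination give the α-methylene ester; C7 is not enolisable and the vinyl iodide is inert to LDA at −78 °C.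

Step 11
Reactants: 18 methyl 2-[(2R,4aS,8aR)-8-iodo-4a-methyl-1,2,3,4,4a,5,6,8a-octahydronaphthalen-2-yl]prop-2-enoate
Product: 19 methyl 2-[(2R,4aR,8aR)-8-(hydroxymethyl)-4a-methyl-1,2,3,4,4a,5,6,8a-octahydronaphthalen-2-yl]prop-2-enoate
Conditions: CrCl2 (4 equiv), NiCl2 (2 mol%), paraformaldehyde, DMF/THF, rt
Reagents that add atoms: formaldehyde (from paraformaldehyde) C=O
Why: Nozaki–Hiyama–Kishi coupling: the alkenylchromium(III) formed from the vinyl iodide adds only to formaldehyde (esters and the acrylate are tolerated) with retention of alkene position, giving the C15 allylic alcohol.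

Step 12
Reactants: 19 methyl 2-[(2R,4aR,8aR)-8-(hydroxymethyl)-4a-methyl-1,2,3,4,4a,5,6,8a-octahydronaphthalen-2-yl]prop-2-enoate; 20 p-coumaric acid ((2E)-3-(4-hydroxyphenyl)prop-2-enoic acid)
Product: 21 methyl 2-[(2R,4aR,8aR)-8-({[(2E)-3-(4-hydroxyphenyl)prop-2-enoyl]oxy}methyl)-4a-methyl-1,2,3,4,4a,5,6,8a-octahydronaphthalen-2-yl]prop-2-enoate (CNP0161949.1)
Conditions: PPh3, DIAD, THF, 0 °C to rt
Reagents that add atoms: none
Why: Mitsunobu esterification of the primary allylic alcohol; the carboxylic acid (pKa about 4.5) is engaged in preference to the free phenol (pKa about 9), so no protecting group is needed and no stereocentre is affected.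

## Compound list

1 | p-cresol (4-methylphenol) | Cc1ccc(O)cc1 | starting material
2 | allyltrimethylsilane | C=CC[Si](C)(C)C | starting material
3 | 4-methyl-4-(prop-2-en-1-yl)cyclohexa-2,5-dien-1-one | C=CCC1(C)C=CC(=O)C=C1 | intermediate
4 | (4R)-4-methyl-4-(prop-2-en-1-yl)cyclohex-2-en-1-one | C=CC[C@@]1(C)CCC(=O)C=C1 | intermediate
5 | trimethyl{[(4R)-3,4-dimethyl-4-(prop-2-en-1-yl)cyclohex-1-en-1-yl]oxy}silane (C3 epimers, not isolated) | C=CC[C@@]1(C)CCC(O[Si](C)(C)C)=CC1C | intermediate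
6 | (4R)-3,4-dimethyl-4-(prop-2-en-1-yl)cyclohex-2-en-1-one | C=CC[C@@]1(C)CCC(=O)C=C1C | intermediate
7 | 3-[(1S)-1,2-dimethyl-4-oxocyclohex-2-en-1-yl]propanal | O=CCC[C@@]1(C)CCC(=O)C=C1C | intermediate
8 | methyl (triphenylphosphoranylidene)acetate | COC(=O)C=P(c1ccccc1)(c1ccccc1)c1ccccc1 | starting material
9 | methyl (2E)-5-[(1S)-1,2-dimethyl-4-oxocyclohex-2-en-1-yl]pent-2-enoate | COC(=O)/C=C/CC[C@@]1(C)CCC(=O)C=C1C | intermediate
10 | methyl 2-[(2R,4aS)-4a-methyl-7-oxo-1,2,3,4,4a,5,6,7-octahydronaphthalen-2-yl]acetate | COC(=O)C[C@@H]1CC[C@@]2(C)CCC(=O)C=C2C1 | intermediate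
11 | methyl 2-[(2R,4aS)-8-iodo-4a-methyl-7-oxo-1,2,3,4,4a,5,6,7-octahydronaphthalen-2-yl]acetate | COC(=O)C[C@@H]1CC[C@@]2(C)CCC(=O)C(I)=C2C1 | intermediate
12 | methyl 2-[(2R,4aS,7S)-7-hydroxy-8-iodo-4a-methyl-1,2,3,4,4a,5,6,7-octahydronaphthalen-2-yl]acetate | COC(=O)C[C@@H]1CC[C@@]2(C)CC[C@H](O)C(I)=C2C1 | intermediate
13 | methyl 2-[(2R,4aS,7R)-8-iodo-4a-methyl-7-[1-(2-nitrobenzenesulfonyl)hydrazin-1-yl]-1,2,3,4,4a,5,6,7-octahydronaphthalen-2-yl]acetate (not isolated) | COC(=O)C[C@@H]1CC[C@@]2(C)CC[C@@H](N(N)S(=O)(=O)c3ccccc3[N+](=O)[O-])C(I)=C2C1 | intermediate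
14 | methyl 2-[(2R,4aS,7R)-7-diazenyl-8-iodo-4a-methyl-1,2,3,4,4a,5,6,7-octahydronaphthalen-2-yl]acetate (not isolated) | COC(=O)C[C@@H]1CC[C@@]2(C)CC[C@@H](N=N)C(I)=C2C1 | intermediate
15 | methyl 2-[(2R,4aS,8aR)-8-iodo-4a-methyl-1,2,3,4,4a,5,6,8a-octahydronaphthalen-2-yl]acetate | COC(=O)C[C@@H]1CC[C@@]2(C)CCC=C(I)[C@@H]2C1 | intermediate
16 | methyl 3-(dimethylamino)-2-[(2R,4aS,8aR)-8-iodo-4a-methyl-1,2,3,4,4a,5,6,8a-octahydronaphthalen-2-yl]propanoate (epimers at the propanoate C2, not isolated) | COC(=O)C(CN(C)C)[C@@H]1CC[C@@]2(C)CCC=C(I)[C@@H]2C1 | intermediate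
17 | N-methyl quaternary ammonium iodide of 16 (not isolated) | COC(=O)C(C[N+](C)(C)C)[C@@H]1CC[C@@]2(C)CCC=C(I)[C@@H]2C1.[I-] | intermediate
18 | methyl 2-[(2R,4aS,8aR)-8-iodo-4a-methyl-1,2,3,4,4a,5,6,8a-octahydronaphthalen-2-yl]prop-2-enoate | C=C(C(=O)OC)[C@@H]1CC[C@@]2(C)CCC=C(I)[C@@H]2C1 | intermediate
19 | methyl 2-[(2R,4aR,8aR)-8-(hydroxymethyl)-4a-methyl-1,2,3,4,4a,5,6,8a-octahydronaphthalen-2-yl]prop-2-enoate | C=C(C(=O)OC)[C@@H]1CC[C@@]2(C)CCC=C(CO)[C@@H]2C1 | intermediate
20 | p-coumaric acid, (2E)-3-(4-hydroxyphenyl)prop-2-enoic acid | O=C(O)/C=C/c1ccc(O)cc1 | starting material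
21 | methyl 2-[(2R,4aR,8aR)-8-({[(2E)-3-(4-hydroxyphenyl)prop-2-enoyl]oxy}methyl)-4a-methyl-1,2,3,4,4a,5,6,8a-octahydronaphthalen-2-yl]prop-2-enoate | C=C(C(=O)OC)[C@@H]1CC[C@@]2(C)CCC=C(COC(=O)/C=C/c3ccc(O)cc3)[C@@H]2C1 | target

## Step count and risks

Total steps: 12. Longest linear sequence: 12 (p-cresol 1 to 21).

**Step 2 (desymmetrisation).** The enzyme must tell a methyl from an allyl group on the quaternary carbon, so the ee may be low. Fallback, setting out from 3 and returning at 6: a copper/phosphoramidite-catalysed conjugate addition of Me2Zn to 3 gives two diastereomers, each of high ee. The one with the right quaternary centre, (4R,5S)-4,5-dimethyl-4-(prop-2-en-1-yl)cyclohex-2-en-1-one F1, is separated by chromatography. IBX dehydrogenation of its saturated α-side gives (4S)-3,4-dimethyl-4-(prop-2-en-1-yl)cyclohexa-2,5-dien-1-one F2. Stryker's reagent then reduces only the β-monosubstituted enone arm and leaves the β-methyl enone and the allyl group, giving 6.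

**Step 6 (vinylogous Michael).** The α′-enolate (C2 of the enone) could cyclise instead of the γ-methyl and give a bridged bicyclo[3.3.1] product. Fallback, setting out from 9 and returning at 10: IBX dehydrogenation of 9 gives the cross-conjugated dienone methyl (2E)-5-[(1S)-1,2-dimethyl-4-oxocyclohexa-2,5-dien-1-yl]pent-2-enoate F3, which has no α′-hydrogen. The same t-BuOK cyclisation can now only go through the γ-methyl and gives methyl 2-[(2R,4aS)-4a-methyl-7-oxo-1,2,3,4,4a,7-hexahydronaphthalen-2-yl]acetate F4. Hydrogenation with Wilkinson's catalyst saturates only the disubstituted ring alkene and gives 10.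

**Step 9 (Myers transposition).** The Mitsunobu displacement next to the bulky vinyl iodide may be slow or go SN2′. Fallback, setting out from 11 and returning at 19: carbon is introduced first and the transposition is done with palladium.
- Stille coupling of 11 with (tributylstannyl)methanol gives methyl 2-[(2R,4aS)-8-(hydroxymethyl)-4a-methyl-7-oxo-1,2,3,4,4a,5,6,7-octahydronaphthalen-2-yl]acetate F5.
- TBSCl/imidazole gives the silyl ether methyl 2-[(2R,4aS)-8-{[(tert-butyldimethylsilyl)oxy]methyl}-4a-methyl-7-oxo-1,2,3,4,4a,5,6,7-octahydronaphthalen-2-yl]acetate F6.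
- Luche reduction gives the 3β-alcohol methyl 2-[(2R,4aS,7S)-8-{[(tert-butyldimethylsilyl)oxy]methyl}-7-hydroxy-4a-methyl-1,2,3,4,4a,5,6,7-octahydronaphthalen-2-yl]acetate F7.
- Formic acetic anhydride gives the formate methyl 2-[(2R,4aS,7S)-8-{[(tert-butyldimethylsilyl)oxy]methyl}-7-(formyloxy)-4a-methyl-1,2,3,4,4a,5,6,7-octahydronaphthalen-2-yl]acetate F8.
- Pd(OAc)2/PBu3 (Tsuji–Mandai formate hydrogenolysis) ionises anti to the formate and delivers hydride from palladium to C5 on the α-face, giving methyl 2-[(2R,4aS,8aR)-8-{[(tert-butyldimethylsilyl)oxy]methyl}-4a-methyl-1,2,3,4,4a,5,6,8a-octahydronaphthalen-2-yl]acetate F9.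
- The Eschenmoser methylenation of step 10 gives methyl 2-[(2R,4aR,8aR)-8-{[(tert-butyldimethylsilyl)oxy]methyl}-4a-methyl-1,2,3,4,4a,5,6,8a-octahydronaphthalen-2-yl]prop-2-enoate F10.
- TBAF gives 19.

Further compounds
F1 | step 2 | (4R,5S)-4,5-dimethyl-4-(prop-2-en-1-yl)cyclohex-2-en-1-one | C=CC[C@@]1(C)C=CC(=O)C[C@@H]1C
F2 | step 2 | (4S)-3,4-dimethyl-4-(prop-2-en-1-yl)cyclohexa-2,5-dien-1-one | C=CC[C@@]1(C)C=CC(=O)C=C1C
F3 | step 6 | methyl (2E)-5-[(1S)-1,2-dimethyl-4-oxocyclohexa-2,5-dien-1-yl]pent-2-enoate | COC(=O)/C=C/CC[C@@]1(C)C=CC(=O)C=C1C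
F4 | step 6 | methyl 2-[(2R,4aS)-4a-methyl-7-oxo-1,2,3,4,4a,7-hexahydronaphthalen-2-yl]acetate | COC(=O)C[C@@H]1CC[C@@]2(C)C=CC(=O)C=C2C1
F5 | step 9 | methyl 2-[(2R,4aS)-8-(hydroxymethyl)-4a-methyl-7-oxo-1,2,3,4,4a,5,6,7-octahydronaphthalen-2-yl]acetate | COC(=O)C[C@@H]1CC[C@@]2(C)CCC(=O)C(CO)=C2C1
F6 | step 9 | methyl 2-[(2R,4aS)-8-{[(tert-butyldimethylsilyl)oxy]methyl}-4a-methyl-7-oxo-1,2,3,4,4a,5,6,7-octahydronaphthalen-2-yl]acetate | COC(=O)C[C@@H]1CC[C@@]2(C)CCC(=O)C(CO[Si](C)(C)C(C)(C)C)=C2C1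
F7 | step 9 | methyl 2-[(2R,4aS,7S)-8-{[(tert-butyldimethylsilyl)oxy]methyl}-7-hydroxy-4a-methyl-1,2,3,4,4a,5,6,7-octahydronaphthalen-2-yl]acetate | COC(=O)C[C@@H]1CC[C@@]2(C)CC[C@H](O)C(CO[Si](C)(C)C(C)(C)C)=C2C1
F8 | step 9 | methyl 2-[(2R,4aS,7S)-8-{[(tert-butyldimethylsilyl)oxy]methyl}-7-(formyloxy)-4a-methyl-1,2,3,4,4a,5,6,7-octahydronaphthalen-2-yl]acetate | COC(=O)C[C@@H]1CC[C@@]2(C)CC[C@H](OC=O)C(CO[Si](C)(C)C(C)(C)C)=C2C1
F9 | step 9 | methyl 2-[(2R,4aS,8aR)-8-{[(tert-butyldimethylsilyl)oxy]methyl}-4a-methyl-1,2,3,4,4a,5,6,8a-octahydronaphthalen-2-yl]acetate | COC(=O)C[C@@H]1CC[C@@]2(C)CCC=C(CO[Si](C)(C)C(C)(C)C)[C@@H]2C1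
F10 | step 9 | methyl 2-[(2R,4aR,8aR)-8-{[(tert-butyldimethylsilyl)oxy]methyl}-4a-methyl-1,2,3,4,4a,5,6,8a-octahydronaphthalen-2-yl]prop-2-enoate | C=C(C(=O)OC)[C@@H]1CC[C@@]2(C)CCC=C(CO[Si](C)(C)C(C)(C)C)[C@@H]2C1
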